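## Retrosynthetic overview

- The target is reached from a vinyl-substituted 1,2-dioxane by oxidative cleavage of the vinyl group and methyl ester formation; the dioxane is closed by 6-exo-tet attack of a tertiary peroxide anion on a secondary mesylate (inversion), after (Z)-crotylboration of an aldehyde and cobalt-catalysed silylperoxidation of a 1,1-disubstituted alkene.
- The side chain is carried by a 3-alkyl-2,4,4-trimethylcyclohex-2-enone, which is disconnected to a bromo allene plus CO: a radical carbonylative [5+1] annulation that closes the ring through the bond between the carbonyl carbon C1 and the methyl-bearing carbon C2.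
- Enabling feature: the C1(=O)–C2(CH3)=C3 unit of the cyclohexenone is the retron of an acyl radical (ring C6 radical + CO) adding to the central carbon of a 1,1-disubstituted allene C3=C2=CH2, whose terminal CH2 becomes the C2 methyl group; the gem-dimethyl carbon C4 blocks the five-ring alternative.
- The bromo allene comes from a copper-catalysed SN2' union of the side-chain Grignard reagent with a propargylic mesylate made from α,α-dimethyl-γ-butyrolactone.
- Ring order: cyclohexenone first, 1,2-dioxane second.

Key step: step 9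

Remark: the quaternary peroxy carbon (dioxane C6) is created in step 11 without facial control, so every intermediate from there to the dioxane closure is a pair of epimers at this carbon, and the 6R series is secured by chromatographic separation of the cyclic epimers at step 15. Cyclohexenone locants are C1 (C=O), C2 (methyl-bearing), C3 (chain-bearing), C4 (gem-dimethyl), C5, C6; dioxane locants are O1, O2, C3 (CH), C6 (quaternary).

## Route

Step 1
Reactants: 1 3,3-dimethyloxolan-2-one (α,α-dimethyl-γ-butyrolactone)
Product: 2 3,3-dimethyloxolan-2-ol (lactol; racemic hemiacetal carbon)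
Conditions: DIBAL-H (1.1 equiv), CH2Cl2, −78 °C; Rochelle salt work-up
Reagents that add atoms: none
Why: Partial lactone-to-lactol reduction should stop at the hemiacetal because the aluminium alkoxide of the tetrahedral intermediate survives at −78 °C until work-up; the new hemiacetal centre is racemic and is destroyed in step 2.

Step 2
Reactants: 2 3,3-dimethyloxolan-2-ol
Product: 3 3,3-dimethylpent-4-yn-1-ol
Conditions: dimethyl (1-diazo-2-oxopropyl)phosphonate, K2CO3, MeOH, rt to 40 °C
Reagents that add atoms: dimethyl (1-diazo-2-oxopropyl)phosphonate, CC(=O)C(=[N+]=[N-])P(=O)(OC)OC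
Why: Seyferth–Gilbert homologation with the Ohira–Bestmann reagent should convert the open hydroxy aldehyde form of the lactol, which cannot enolise, into the terminal alkyne.

Step 3
Reactants: 3 3,3-dimethylpent-4-yn-1-ol
Product: 4 5-bromo-3,3-dimethylpent-1-yne
Conditions: CBr4, PPh3, CH2Cl2, 0 °C
Reagents that add atoms: tetrabromomethane, BrC(Br)(Br)Br
Why: Appel bromination of the unhindered primary alcohol proceeds by SN2 on the alkoxyphosphonium ion and leaves the alkyne untouched.

Step 4
Reactants: 4 5-bromo-3,3-dimethylpent-1-yne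
Product: 5 6-bromo-4,4-dimethylhex-2-yn-1-ol
Conditions: n-BuLi (1.05 equiv), THF, −78 °C; (CH2O)n, −78 °C to rt
Reagents that add atoms: formaldehyde (as paraformaldehyde), C=O
Why: Deprotonation of the terminal alkyne is far faster than attack of n-BuLi on the primary bromide at −78 °C, and the lithium acetylide adds to formaldehyde (acetylide hydroxymethylation).

Step 5
Reactants: 5 6-bromo-4,4-dimethylhex-2-yn-1-ol
Product: 6 6-bromo-4,4-dimethylhex-2-yn-1-yl methanesulfonate
Conditions: MsCl, Et3N, CH2Cl2, −20 to 0 °C
Reagents that add atoms: methanesulfonyl chloride, CS(=O)(=O)Cl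
Why: Sulfonylation of a primary propargylic alcohol is routine and gives the leaving group for the SN2' step.

Step 6
Reactants: 7 3-methylbut-3-en-1-ol; 8 tert-butyl(2-iodoethoxy)dimethylsilane
Product: 9 6-[(tert-butyldimethylsilyl)oxy]-3-methylidenehexan-1-ol
Conditions: 7, n-BuLi (2.1 equiv), TMEDA, Et2O/hexane, 0 °C to rt; then 8, THF, −78 °C to rt
Reagents that add atoms: none
Why: Alkoxide-directed allylic lithiation of isoprenol gives the dianion, which should be alkylated at the former methyl carbon by the primary iodide (dianion alkylation of 3-methylbut-3-en-1-ol).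

Step 7
Reactants: 9 6-[(tert-butyldimethylsilyl)oxy]-3-methylidenehexan-1-ol
Product: 10 [(6-bromo-4-methylidenehexyl)oxy](tert-butyl)dimethylsilane
Conditions: CBr4, PPh3, CH2Cl2, 0 °C
Reagents that add atoms: tetrabromomethane, BrC(Br)(Br)Br
Why: Appel bromination of the primary alcohol is compatible with the silyl ether and the 1,1-disubstituted alkene.

Step 8
Reactants: 10 [(6-bromo-4-methylidenehexyl)oxy](tert-butyl)dimethylsilane; 6 6-bromo-4,4-dimethylhex-2-yn-1-yl methanesulfonate
Product: 12 {[7-(4-bromo-2-methylbutan-2-yl)-4-methylidenenona-7,8-dien-1-yl]oxy}(tert-butyl)dimethylsilane (bromo allene), via Grignard reagent 11 (not isolated)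
Conditions: 10, Mg, THF, rt; then CuBr·SMe2 (10 mol %, monovalent copper), 6, THF, −78 to −40 °C
Reagents that add atoms: none
Why: Copper-catalysed anti SN2' substitution of a primary propargylic mesylate by a Grignard reagent should deliver the alkyl group to the distal alkyne carbon and give the 1,1-disubstituted allene, while the primary alkyl bromide and the silyl ether are inert below −40 °C.

Step 9
Reactants: 12 bromo allene
Product: 13 3-{6-[(tert-butyldimethylsilyl)oxy]-3-methylidenehexyl}-2,4,4-trimethylcyclohex-2-en-1-one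
Conditions: CO (80 atm), Bu3SnH (1.2 equiv), AIBN (0.2 equiv), C6H6 (0.01 M), 80 °C
Reagents that add atoms: carbon monoxide, [C-]#[O+]
Why: Proposed new method: Bu3Sn• abstracts bromine from 12, the primary radical (future ring C6) is carbonylated under 80 atm of CO faster than it is reduced at 0.01 M, the nucleophilic acyl radical (C1) adds to the central sp carbon (C2) of the allene, and the resulting 2-acylallyl radical takes a hydrogen atom from Bu3SnH at its unhindered CH2 terminus, which becomes the C2 methyl group and leaves C2=C3 conjugated with the new ketone. The closest known reaction type is the tin hydride-mediated radical carbonylation of alkenyl halides with acyl radical cyclisation onto alkenes (radical [n+1] annulation to cycloalkanones), combined with the known preference of radicals for the central carbon of an allene when an allyl radical results; the combination on an allene, which gives the enone oxidation level directly, is not documented. The cyclohexenone is closed by the C1–C2 bond in a six-membered closure that is exo with respect to the consumed C2=CH2 π bond, whose orbital lies in the plane of the tether on C3, so that C3=C2 stays endocyclic. No stereocentre is formed. The step needs six-ring closure at C2 in preference to 5-exo attack at C3 and to five-ring closure of the alkyl radical before carbonylation: C3 is fully substituted and flanked by the quaternary C4, so attack there would create two adjacent quaternary centres and an unstabilised vinyl radical, whereas attack at C2 gives a delocalised allyl radical, and the gem-dimethyl group favours the coiled conformer (Thorpe–Ingold effect). Hydrogen delivery to the tertiary C3 terminus is sterically disfavoured, and any exo-methylene isomer formed that way would isomerise to the same conjugated enone on mild base treatment.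

Step 10
Reactants: 13 silyl ether enone
Product: 14 3-(6-hydroxy-3-methylidenehexyl)-2,4,4-trimethylcyclohex-2-en-1-one
Conditions: TBAF, THF, 0 °C to rt
Reagents that add atoms: none
Why: Fluoride cleavage of the primary silyl ether is done before the peroxide is installed, because fluoride would also cleave a silyl peroxide.

Step 11
Reactants: 14 3-(6-hydroxy-3-methylidenehexyl)-2,4,4-trimethylcyclohex-2-en-1-one
Product: 15 3-{6-hydroxy-3-methyl-3-[(triethylsilyl)peroxy]hexyl}-2,4,4-trimethylcyclohex-2-en-1-one (both epimers at the peroxy carbon)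
Conditions: Co(acac)2 (10 mol %, divalent cobalt), O2 (1 atm), Et3SiH, ClCH2CH2Cl, rt
Reagents that add atoms: dioxygen, O=O; triethylsilane, CC[SiH](CC)CC
Why: In this Mukaiyama–Isayama silylperoxidation, hydrogen-atom transfer from a cobalt hydride to the electron-rich 1,1-disubstituted alkene gives the tertiary radical, which is trapped by O2 and silylated, while the hindered, electron-poor tetrasubstituted enone should not react; the quaternary peroxy carbon is formed without facial control.

Step 12
Reactants: 15 silylperoxy alcohol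
Product: 16 4-methyl-4-[(triethylsilyl)peroxy]-6-(2,6,6-trimethyl-3-oxocyclohex-1-en-1-yl)hexanal (both C4 epimers)
Conditions: Dess–Martin periodinane, CH2Cl2, 0 °C to rt
Reagents that add atoms: none
Why: Dess–Martin oxidation of the primary alcohol is mild and neutral enough to leave the silyl peroxide and the enone intact.

Step 13
Reactants: 16 silylperoxy aldehyde
Product: 17 3-{(6S,7S)-6-hydroxy-3,7-dimethyl-3-[(triethylsilyl)peroxy]non-8-en-1-yl}-2,4,4-trimethylcyclohex-2-en-1-one (both epimers at the peroxy carbon)
Conditions: (Z)-crotyl-B(Ipc)2 (made in the flask beforehand from (+)-Ipc2BOMe, cis-2-butene, n-BuLi, KOt-Bu and BF3·OEt2), THF/Et2O, −78 °C; then HOCH2CH2NH2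
Reagents that add atoms: (Z)-crotyl-B(Ipc)2, C/C=C\CB([C@H]1C[C@H]2C[C@@H]([C@@H]1C)C2(C)C)[C@H]1C[C@H]2C[C@@H]([C@@H]1C)C2(C)C
Why: In this Brown crotylboration the (Z)-crotyl group reacts through a chair Zimmerman–Traxler transition state to give the syn relationship of the new methyl and hydroxyl carbons, and the isopinocampheyl groups of the (−)-α-pinene series direct attack to the Re face of the aldehyde so that both new centres are S; the hindered ketone does not react at −78 °C, and the vinyl group serves as a non-acidic precursor of the ester.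

Step 14
Reactants: 17 homoallylic alcohol
Product: 18 (3S,4S)-3,7-dimethyl-7-[(triethylsilyl)peroxy]-9-(2,6,6-trimethyl-3-oxocyclohex-1-en-1-yl)non-1-en-4-yl methanesulfonate (both C7 epimers)
Conditions: MsCl, Et3N, CH2Cl2, 0 °C
Reagents that add atoms: methanesulfonyl chloride, CS(=O)(=O)Cl
Why: Mesylation of the secondary alcohol takes place at oxygen and keeps the carbinol configuration.

Step 15
Reactants: 18 secondary mesylate
Product: 20 (3R,6R)-3-[(2S)-but-3-en-2-yl]-6-methyl-6-[2-(2,6,6-trimethyl-3-oxocyclohex-1-en-1-yl)ethyl]-1,2-dioxane (after removal of its 6S epimer), via hydroperoxy mesylate 19 (not isolated)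
Conditions: TBAF (1.1 equiv), THF, 0 °C to rt; chromatographic separation of the C6 epimers
Reagents that add atoms: none
Why: Fluoride cleaves the Si–O bond and the tertiary peroxide anion should displace the secondary mesylate in a 6-exo-tet SN2 reaction (intramolecular peroxide alkylation), which inverts the carbinol carbon to the required 3R configuration; the neighbouring carbon carries a vinyl group and is not acidic, so E1cB loss of the mesylate is excluded, and the cyclic 6R and 6S epimers are separated here.

Step 16
Reactants: 20 vinyl dioxane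
Product: 22 (2R)-2-{(3R,6R)-6-methyl-6-[2-(2,6,6-trimethyl-3-oxocyclohex-1-en-1-yl)ethyl]-1,2-dioxan-3-yl}propanoic acid, via peroxy aldehyde 21 (not isolated)
Conditions: O3, CH2Cl2, −78 °C (Sudan red 7B end-point); Me2S; then NaClO2, NaH2PO4, 2-methylbut-2-ene, t-BuOH/H2O, 0 °C
Reagents that add atoms: ozone, [O-][O+]=O; sodium chlorite, [Na+].[O-]Cl=O
Why: Ozonolysis should cleave the electron-rich monosubstituted alkene faster than the conjugated tetrasubstituted enone, the dialkyl peroxide is inert to ozone, Me2S and chlorite, and immediate buffered Pinnick oxidation of the crude aldehyde protects the α-stereocentre from epimerisation.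

Step 17
Reactants: 22 dioxane propanoic acid
Product: 23 methyl (2R)-2-{(3R,6R)-6-methyl-6-[2-(2,6,6-trimethyl-3-oxocyclohex-1-en-1-yl)ethyl]-1,2-dioxan-3-yl}propanoate (diacarperoxide A)
Conditions: Me3SiCHN2, MeOH/toluene, 0 °C
Reagents that add atoms: trimethylsilyldiazomethane, C[Si](C)(C)C=[N+]=[N-]
Why: Methyl esterification with trimethylsilyldiazomethane is neutral, so neither the 1,2-dioxane nor the α-stereocentre is disturbed.

## Compound list

1 | 3,3-dimethyloxolan-2-one | CC1(C)CCOC1=O | starting material
2 | 3,3-dimethyloxolan-2-ol (racemic lactol) | CC1(C)CCOC1O | intermediate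
3 | 3,3-dimethylpent-4-yn-1-ol | C#CC(C)(C)CCO | intermediate
4 | 5-bromo-3,3-dimethylpent-1-yne | C#CC(C)(C)CCBr | intermediate
5 | 6-bromo-4,4-dimethylhex-2-yn-1-ol | OCC#CC(C)(C)CCBr | intermediate
6 | 6-bromo-4,4-dimethylhex-2-yn-1-yl methanesulfonate | CS(=O)(=O)OCC#CC(C)(C)CCBr | intermediate
7 | 3-methylbut-3-en-1-ol | CC(=C)CCO | starting material
8 | tert-butyl(2-iodoethoxy)dimethylsilane | CC(C)(C)[Si](C)(C)OCCI | starting material
9 | 6-[(tert-butyldimethylsilyl)oxy]-3-methylidenehexan-1-ol | OCCC(=C)CCCO[Si](C)(C)C(C)(C)C | intermediate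
10 | [(6-bromo-4-methylidenehexyl)oxy](tert-butyl)dimethylsilane | BrCCC(=C)CCCO[Si](C)(C)C(C)(C)C | intermediate
11 | bromo{6-[(tert-butyldimethylsilyl)oxy]-3-methylidenehexyl}magnesium (Grignard reagent, not isolated) | Br[Mg]CCC(=C)CCCO[Si](C)(C)C(C)(C)C | intermediate
12 | {[7-(4-bromo-2-methylbutan-2-yl)-4-methylidenenona-7,8-dien-1-yl]oxy}(tert-butyl)dimethylsilane | C=C=C(CCC(=C)CCCO[Si](C)(C)C(C)(C)C)C(C)(C)CCBr | intermediate
13 | 3-{6-[(tert-butyldimethylsilyl)oxy]-3-methylidenehexyl}-2,4,4-trimethylcyclohex-2-en-1-one | CC1=C(CCC(=C)CCCO[Si](C)(C)C(C)(C)C)C(C)(C)CCC1=O | intermediate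
14 | 3-(6-hydroxy-3-methylidenehexyl)-2,4,4-trimethylcyclohex-2-en-1-one | CC1=C(CCC(=C)CCCO)C(C)(C)CCC1=O | intermediate
15 | 3-{6-hydroxy-3-methyl-3-[(triethylsilyl)peroxy]hexyl}-2,4,4-trimethylcyclohex-2-en-1-one (both epimers at the peroxy carbon) | CC1=C(CCC(C)(OO[Si](CC)(CC)CC)CCCO)C(C)(C)CCC1=O | intermediate
16 | 4-methyl-4-[(triethylsilyl)peroxy]-6-(2,6,6-trimethyl-3-oxocyclohex-1-en-1-yl)hexanal (both C4 epimers) | CC1=C(CCC(C)(OO[Si](CC)(CC)CC)CCC=O)C(C)(C)CCC1=O | intermediate
17 | 3-{(6S,7S)-6-hydroxy-3,7-dimethyl-3-[(triethylsilyl)peroxy]non-8-en-1-yl}-2,4,4-trimethylcyclohex-2-en-1-one (both epimers at the peroxy carbon) | C=C[C@H](C)[C@@H](O)CCC(C)(OO[Si](CC)(CC)CC)CCC1=C(C)C(=O)CCC1(C)C | intermediate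
18 | (3S,4S)-3,7-dimethyl-7-[(triethylsilyl)peroxy]-9-(2,6,6-trimethyl-3-oxocyclohex-1-en-1-yl)non-1-en-4-yl methanesulfonate (both C7 epimers) | C=C[C@H](C)[C@@H](OS(C)(=O)=O)CCC(C)(OO[Si](CC)(CC)CC)CCC1=C(C)C(=O)CCC1(C)C | intermediate
19 | (3S,4S)-7-hydroperoxy-3,7-dimethyl-9-(2,6,6-trimethyl-3-oxocyclohex-1-en-1-yl)non-1-en-4-yl methanesulfonate (both C7 epimers, not isolated) | C=C[C@H](C)[C@@H](OS(C)(=O)=O)CCC(C)(OO)CCC1=C(C)C(=O)CCC1(C)C | intermediate
20 | (3R,6R)-3-[(2S)-but-3-en-2-yl]-6-methyl-6-[2-(2,6,6-trimethyl-3-oxocyclohex-1-en-1-yl)ethyl]-1,2-dioxane | C=C[C@H](C)[C@H]1CC[C@@](C)(CCC2=C(C)C(=O)CCC2(C)C)OO1 | intermediate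
21 | (2R)-2-{(3R,6R)-6-methyl-6-[2-(2,6,6-trimethyl-3-oxocyclohex-1-en-1-yl)ethyl]-1,2-dioxan-3-yl}propanal (not isolated) | O=C[C@H](C)[C@H]1CC[C@@](C)(CCC2=C(C)C(=O)CCC2(C)C)OO1 | intermediate
22 | (2R)-2-{(3R,6R)-6-methyl-6-[2-(2,6,6-trimethyl-3-oxocyclohex-1-en-1-yl)ethyl]-1,2-dioxan-3-yl}propanoic acid | OC(=O)[C@H](C)[C@H]1CC[C@@](C)(CCC2=C(C)C(=O)CCC2(C)C)OO1 | intermediate
23 | methyl (2R)-2-{(3R,6R)-6-methyl-6-[2-(2,6,6-trimethyl-3-oxocyclohex-1-en-1-yl)ethyl]-1,2-dioxan-3-yl}propanoate (diacarperoxide A) | COC(=O)[C@H](C)[C@H]1CC[C@@](C)(CCC2=C(C)C(=O)CCC2(C)C)OO1 | target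

## Step count and risks

Total step count: 17. Longest linear sequence: 15 steps (steps 1–5 and 8–17, from lactone 1); the side-chain branch (steps 6 and 7) joins at step 8.

**Steps most likely to fail**

1. Step 9 (Proposed new method). Hydrogen transfer to the alkyl or acyl radical may outrun carbonylation and ring closure, the alkyl radical may close a five-membered ring onto the allene before it meets CO, or stannyl radicals may add reversibly to the allene and divert material to open-chain products. The fallback uses known chemistry, sets out from Grignard reagent 11 (made from bromide 10 as in step 8) and comes back to the route at enone 13. 2-Methylpentan-3-one and methyl acrylate are combined with KOt-Bu; Michael addition at the more substituted α-carbon gives methyl 4,4-dimethyl-5-oxoheptanoate F1, which undergoes Claisen cyclisation in the same flask to 2,4,4-trimethylcyclohexane-1,3-dione F2, the ring again being closed through the bond between the carbonyl carbon and the methyl-bearing carbon. Acid-catalysed etherification (i-BuOH, TsOH, removal of water) at the less hindered carbonyl gives 3-isobutoxy-2,6,6-trimethylcyclohex-2-en-1-one F3. Addition of 11 to the remaining ketone gives 1-{6-[(tert-butyldimethylsilyl)oxy]-3-methylidenehexyl}-3-isobutoxy-2,6,6-trimethylcyclohex-2-en-1-ol F4, and brief treatment with dilute aqueous acid (Stork–Danheiser transposition) returns 13.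

2. Step 15. Elimination of the hindered secondary mesylate by the basic peroxide anion or by fluoride, or conjugate attack of the peroxide anion on the enone, may outrun the 6-exo-tet displacement, and the cyclic C6 epimers may separate poorly. The fallback closes the dioxane at the quaternary carbon instead, sets out from alcohol 14 and comes back at dioxane 20. Dess–Martin oxidation gives 4-methylidene-6-(2,6,6-trimethyl-3-oxocyclohex-1-en-1-yl)hexanal F5; the (Z)-crotylboration of step 13 gives 3-[(6S,7S)-6-hydroxy-7-methyl-3-methylidenenon-8-en-1-yl]-2,4,4-trimethylcyclohex-2-en-1-one F6; mesylation gives (3S,4S)-3-methyl-7-methylidene-9-(2,6,6-trimethyl-3-oxocyclohex-1-en-1-yl)non-1-en-4-yl methanesulfonate F7. Displacement with hydrogen peroxide (H2O2, KOH, MeOH/THF, inversion) gives 3-[(6R,7S)-6-hydroperoxy-7-methyl-3-methylidenenon-8-en-1-yl]-2,4,4-trimethylcyclohex-2-en-1-one F8. Hg(OAc)2 (divalent mercury) in CH2Cl2 then induces 6-exo attack of the hydroperoxide on the 1,1-disubstituted alkene to give the organomercurial {(6R)-6-[(2S)-but-3-en-2-yl]-3-[2-(2,6,6-trimethyl-3-oxocyclohex-1-en-1-yl)ethyl]-1,2-dioxan-3-yl}methylmercury acetate F9, and brief NaBH4/NaOH demercuration at 0 °C returns 20 after separation from its C6 epimer.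

3. Step 16. Ozone may over-oxidise the tetrasubstituted enone double bond, and the β-peroxy aldehyde may suffer retro-oxa-Michael ring opening or α-epimerisation before it is oxidised. The fallback avoids ozone, sets out from vinyl dioxane 20 and comes back at aldehyde 21. Dihydroxylation with OsO4 (catalytic) and N-methylmorpholine N-oxide, which is selective for the monosubstituted alkene, gives (3S)-3-{(3R,6R)-6-methyl-6-[2-(2,6,6-trimethyl-3-oxocyclohex-1-en-1-yl)ethyl]-1,2-dioxan-3-yl}butane-1,2-diol F10; cleavage with NaIO4 in buffered aqueous THF gives 21, which is oxidised at once with NaClO2 as in step 16.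

Further compounds
F1 | step 9 | methyl 4,4-dimethyl-5-oxoheptanoate | CCC(=O)C(C)(C)CCC(=O)OC
F2 | step 9 | 2,4,4-trimethylcyclohexane-1,3-dione | CC1C(=O)CCC(C)(C)C1=O
F3 | step 9 | 3-isobutoxy-2,6,6-trimethylcyclohex-2-en-1-one | CC1=C(OCC(C)C)CCC(C)(C)C1=O
F4 | step 9 | 1-{6-[(tert-butyldimethylsilyl)oxy]-3-methylidenehexyl}-3-isobutoxy-2,6,6-trimethylcyclohex-2-en-1-ol | CC1=C(OCC(C)C)CCC(C)(C)C1(O)CCC(=C)CCCO[Si](C)(C)C(C)(C)C
F5 | step 15 | 4-methylidene-6-(2,6,6-trimethyl-3-oxocyclohex-1-en-1-yl)hexanal | CC1=C(CCC(=C)CCC=O)C(C)(C)CCC1=O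
F6 | step 15 | 3-[(6S,7S)-6-hydroxy-7-methyl-3-methylidenenon-8-en-1-yl]-2,4,4-trimethylcyclohex-2-en-1-one | C=C[C@H](C)[C@@H](O)CCC(=C)CCC1=C(C)C(=O)CCC1(C)C
F7 | step 15 | (3S,4S)-3-methyl-7-methylidene-9-(2,6,6-trimethyl-3-oxocyclohex-1-en-1-yl)non-1-en-4-yl methanesulfonate | C=C[C@H](C)[C@@H](OS(C)(=O)=O)CCC(=C)CCC1=C(C)C(=O)CCC1(C)C
F8 | step 15 | 3-[(6R,7S)-6-hydroperoxy-7-methyl-3-methylidenenon-8-en-1-yl]-2,4,4-trimethylcyclohex-2-en-1-one | C=C[C@H](C)[C@H](OO)CCC(=C)CCC1=C(C)C(=O)CCC1(C)C
F9 | step 15 | {(6R)-6-[(2S)-but-3-en-2-yl]-3-[2-(2,6,6-trimethyl-3-oxocyclohex-1-en-1-yl)ethyl]-1,2-dioxan-3-yl}methylmercury acetate (both epimers at the quaternary carbon) | C=C[C@H](C)[C@H]1CCC(C[Hg]OC(C)=O)(CCC2=C(C)C(=O)CCC2(C)C)OO1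
F10 | step 16 | (3S)-3-{(3R,6R)-6-methyl-6-[2-(2,6,6-trimethyl-3-oxocyclohex-1-en-1-yl)ethyl]-1,2-dioxan-3-yl}butane-1,2-diol (both C2 epimers) | OCC(O)[C@H](C)[C@H]1CC[C@@](C)(CCC2=C(C)C(=O)CCC2(C)C)OO1
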